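- oak: left-handed substrate 0.050 M; right-handed substrate 0.050 M; reagent 0.11 M (fed, over 25 min); precatalyst 80 µM; the very flask that is asked about, followed so far
- flask: left-handed substrate 0.050 M; reagent 0.110 M (fed, over 25 min); precatalyst 80 µM; right-handed substrate 0.050 M; time 1.5 h

- oak (time / min: left-handed substrate / %, right-handed substrate / %, left-handed product / %): 2.00: 49.6, 50.3, 0.3; 5.00: 48.8, 48.9, 2.1; 12.0: 41.8, 43.9, 8.7; 25.0: 26.4, 30.3, 24.4

(standard deviation of a reading: 0.3 percentage points)

- reagent is single-handed; left-handed substrate and right-handed substrate are mirror images of each other, charged as a racemate, each of them at the stated concentration
- an excess is below zero if the other one leads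
- the handed part of reagent does not stay in what it makes, so the products of the two hands are mirror images too

* part of the left-handed substrate and right-handed substrate charged together that has reacted at 1.5 h
* excess of left-handed product over right-handed product in the product at 1.5 h
* excess of right-handed substrate over left-handed substrate among what is left of the two at 1.5 h

I began with the easy count, the reagent. At 25.0 min the oak run had its whole charge of reagent in, and the substrates had lost 43.3%. At one reagent per substrate, c(reagent) stood at 0.0667 M.

Two extreme flasks could be solved in the head. If the hands never crossed, each would run down on its own. The product split at 12.0 min read as a selectivity factor of 1.55, and that predicted an excess of right-handed substrate of 13.8% at 25.0 min. If the hands crossed far faster than they reacted, the excess would be zero. The reading was 6.88%, half of the first extreme, so I took the flask to lie between them.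

So I followed one substrate molecule. At each moment it could react or cross. Reacting goes with c(reagent). Crossing, if it holds steady, does not. Where making and erasing of excess balance, the excess is therefore proportional to c(reagent). I carried the excess per reagent, the excess divided by c(reagent) at that moment: 1.03 M⁻¹.

The forecast gave 86%, 4.2% and 26%, and said: “Catalyst death after 25 min remains the main risk, so the ranges are wide.” I took its conversion, which leaves 0.0240 M of reagent at 1.5 h. My rule then gave 2.47%, not its 26%, and I held to mine.

The flask gave 86.8%, 1.19% and 3.77%.

    left-handed substrate + racemization catalyst ⇌ right-handed substrate + racemization catalyst, rate k1*[racemization catalyst]*[left-handed substrate] forward; the back reaction follows from the equilibrium constant (k = 11.0 M⁻¹ s⁻¹)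
    precatalyst → racemization catalyst (k = 0.00390 s⁻¹)
    reagent + right-handed substrate → right-handed product (k = 0.00780 M⁻¹ s⁻¹)
    reagent + left-handed substrate → left-handed product (k = 0.0130 M⁻¹ s⁻¹)
    left-handed product ⇌ right-handed product (k = 5.40 × 10⁻⁴ s⁻¹)

With the crossing struck out, the part of the substrates reacted in the flask stood at 85.8%. The reagent left in the flask, 21% of its charge, gives 2.39% by the excess per reagent, less than the result.

In the neighbour flask with 0.28 M of reagent, full conversion leaves 0.180 M, and the same quantity gives 18.5%. That flask computed 24.9%, with >99.9% reacted.

The earlier runs and the new flask stem from a simulated flask with made-up constants; the scatter is artificial.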